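Ring B is cut on both sides of its C7–C8 unit (eudesmane numbering). C9 lies β to the C1 oxygen, and C6 and C8 are carbinol carbons, so ring A can carry C9 as the CH2 of a 1-silyloxycyclopropane (a masked C1-ketone homoenolate) next to a C6 aldehyde. In one Lewis-acid operation a silyl enol ether adds through C7 to the aldehyde, and the C8 oxocarbenium ion so formed is captured by the strained C9–C1 bond. This formal [4+2] annulation forms C6–C7 and C8–C9, closes ring B and sets C6, C7 and C8. The precursor is a bicyclo[4.1.0]heptane carbaldehyde that holds no decalin.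

Key step: step 7

Remark on numbering: ring A = C1 (CHOH), C2, C3, C4 (bears C15), C5, C10 (bears methyl C14); ring B = C5, C6 (CHOH), C7 (bears C11(=C13H2)–C12), C8 (ester oxygen), C9 (CH2), C10; β is the face of the C10 methyl group, α the opposite face; PMB = 4-methoxybenzyl.
Remark on starting materials: 3-[(4-methoxybenzyl)oxy]propanal (1) is taken as a catalogue compound; if it has to be made, one oxidation of the catalogue alcohol is added.

Step 1
Reactants: 1 3-[(4-methoxybenzyl)oxy]propanal; 2 pent-1-en-3-one (ethyl vinyl ketone)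
Product: 4 (R)-4-{[(4-methoxybenzyl)oxy]methyl}-2-methylcyclohex-2-en-1-one, via keto aldehyde 3 (not isolated)
Conditions: (S)-2-[diphenyl(trimethylsilyloxy)methyl]pyrrolidine (10 mol %), ethyl 3,4-dihydroxybenzoate (20 mol %), neat, 4 °C; then Bn2NH·CF3CO2H (20 mol %), toluene, 50 °C
Reagents that add atoms: none
Why: Enamine-catalysed Michael addition sets C4, because the bulky diarylsilyloxymethyl group of the (S)-catalyst shields one face of the E-enamine and should give (S)-3, and the amine-salt-catalysed intramolecular aldol condensation then closes ring A under non-basic conditions that avoid β-elimination of the PMB ether.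

Step 2
Reactants: 4 (R)-4-{[(4-methoxybenzyl)oxy]methyl}-2-methylcyclohex-2-en-1-one
Product: 5 trimethyl({(3S,4R)-4-{[(4-methoxybenzyl)oxy]methyl}-2-methyl-3-vinylcyclohex-1-en-1-yl}oxy)silane (vinyl trans to CH2OPMB)
Conditions: CH2=CHMgBr, CuBr·SMe2 (10 mol %), TMSCl, HMPA, THF, −78 °C; Et3N, pentane work-up
Reagents that add atoms: vinylmagnesium bromide, C=C[Mg]Br; chlorotrimethylsilane, C[Si](C)(C)Cl
Why: Copper-catalysed conjugate addition of the vinyl Grignard reagent should occur anti to the C4 substituent and so set C5 (trans), and TMSCl traps the enolate regiospecifically as the C1=C10 silyl enol ether.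

Step 3
Reactants: 5 trimethyl({(3S,4R)-4-{[(4-methoxybenzyl)oxy]methyl}-2-methyl-3-vinylcyclohex-1-en-1-yl}oxy)silane
Product: 6 3-{[(4-methoxybenzyl)oxy]methyl}-1-methyl-6-(trimethylsilyloxy)-2-vinylbicyclo[4.1.0]heptane (cyclopropane CH2 = C9, trans to vinyl and cis to CH2OPMB; OSiMe3 and CH3 on the face of the vinyl group)
Conditions: Et2Zn, CH2I2, CH2Cl2, 0 °C → rt
Reagents that add atoms: diiodomethane, ICI
Why: Simmons–Smith cyclopropanation of the electron-rich enol ether, which reacts much faster than the vinyl group, should deliver the CH2 (C9) anti to the pseudoaxial C5 vinyl group and on the face of the coordinating PMB ether, which fixes the quaternary centre C10 with C9 trans to C6.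

Step 4
Reactants: 6 3-{[(4-methoxybenzyl)oxy]methyl}-1-methyl-6-(trimethylsilyloxy)-2-vinylbicyclo[4.1.0]heptane
Product: 7 3-{[(4-methoxybenzyl)oxy]methyl}-1-methyl-6-(trimethylsilyloxy)bicyclo[4.1.0]heptane-2-carbaldehyde (CHO trans to the cyclopropane CH2 and trans to CH2OPMB)
Conditions: O3, CH2Cl2, −78 °C (Sudan Red end point); then PPh3, −78 °C → rt
Reagents that add atoms: ozone, [O-][O+]=O
Why: Ozonolysis with reductive work-up cleaves the only alkene to the C6 aldehyde, while the tertiary cyclopropyl silyl ether, the PMB ether and the all-trans C5 configuration should survive at −78 °C.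

Step 5
Reactants: 8 4-(trimethylsilyl)but-3-yn-1-ol
Product: 9 4-(trimethylsilyl)but-3-ynal
Conditions: Dess–Martin periodinane, CH2Cl2, 0 °C → rt
Reagents that add atoms: none
Why: Dess–Martin oxidation gives the aldehyde under near-neutral conditions that should avoid isomerisation of the β,γ-ynal to the allenal.

Step 6
Reactants: 9 4-(trimethylsilyl)but-3-ynal
Product: 10 (Z)-trimethyl{[4-(trimethylsilyl)but-1-en-3-yn-1-yl]oxy}silane (Z isomer shown; the E isomer is expected to react alike)
Conditions: TMSOTf, Et3N, Et2O, 0 °C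
Reagents that add atoms: trimethylsilyl trifluoromethanesulfonate, C[Si](C)(C)OS(=O)(=O)C(F)(F)F
Why: Soft enolisation and O-silylation of the acidic propargylic aldehyde gives the conjugated silyl enol ether, whose only enol-type nucleophilic carbon is the one that becomes C7.

Step 7
Reactants: 7 3-{[(4-methoxybenzyl)oxy]methyl}-1-methyl-6-(trimethylsilyloxy)bicyclo[4.1.0]heptane-2-carbaldehyde; 10 (Z)-trimethyl{[4-(trimethylsilyl)but-1-en-3-yn-1-yl]oxy}silane
Product: 12 trans-decalone diol (C1 ketone; 4α-CH2OPMB; 5α-H; 6α-OH; 7β-ethynyl; 8α-OH; 10β-CH3), via tris-silyl decalone 11 (not isolated)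
Conditions: TMSOTf (15 mol %), 2,6-di-tert-butyl-4-methylpyridine (20 mol %), CH2Cl2, −78 → −40 °C, slow addition of 10; then K2CO3 (cat.), MeOH, 0 °C → rt
Reagents that add atoms: none
Why: Proposed new method: TMSOTf turns the C6 aldehyde into a silyloxocarbenium ion, 10 adds to it through C7 (Mukaiyama-type addition), and the C8 silyloxocarbenium ion so formed is attacked within the molecule by the C9–C1 σ bond of the cyclopropyl silyl ether (a C1-ketone homoenolate equivalent), which gives the C1 ketone and returns TMSOTf; methanolysis then removes the two O–SiMe3 groups and the alkynyl SiMe3 group. The closest known reaction types are the Mukaiyama aldol–Prins cascade of enol ethers and the Lewis-acid cyclisation of cyclopropyl silyl ethers onto oxocarbenium ions, whose union as an intermolecular formal [4+2] annulation of a 1,4-dipole equivalent has not been shown. Ring B closes by 6-exo-trig attack of C9 on the exocyclic C8=O+ bond through a chair, with corner attack (inversion) at the cyclopropane CH2, and the ring fusion comes out trans because C9 and C6 are trans on ring A. C6 is set by Felkin–Anh addition anti to the quaternary C10 (6α-O), C7 by the open antiperiplanar transition state of silyl-triflate-catalysed enol ether additions (syn adduct, 7β-ethynyl), and C8 by the chair, in which the silyloxy group lies equatorial to avoid the axial C10 methyl group (8α-O). The step needs addition of 10 to C6 before any opening of the cyclopropane and ring closure before a second molecule of 10 adds: the first is secured because the cyclopropane could reach C6 only through a four-membered ring, the second by the fast six-membered closure together with slow addition of 10 and a hindered pyridine base that removes triflic acid.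

Step 8
Reactants: 13 ethyl 2-(hydroxymethyl)acrylate
Product: 14 ethyl 2-{[(tert-butyldimethylsilyl)oxy]methyl}acrylate
Conditions: TBSCl, imidazole, CH2Cl2, 0 °C → rt
Reagents that add atoms: tert-butyldimethylsilyl chloride, CC(C)(C)[Si](C)(C)Cl
Why: Standard silylation of the primary allylic alcohol (silyl ether protection).

Step 9
Reactants: 14 ethyl 2-{[(tert-butyldimethylsilyl)oxy]methyl}acrylate
Product: 15 2-{[(tert-butyldimethylsilyl)oxy]methyl}acrylic acid
Conditions: LiOH, THF/H2O, 0 °C; then cold aq. HCl to pH 4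
Reagents that add atoms: lithium hydroxide, [Li+].[OH-]
Why: Saponification of the ethyl ester at 0 °C should leave the silyl ether intact, and the 2-substituted acrylate resists conjugate addition of hydroxide.

Step 10
Reactants: 12 trans-decalone diol (C1 ketone; 4α-CH2OPMB; 6α-OH; 7β-ethynyl; 8α-OH); 15 2-{[(tert-butyldimethylsilyl)oxy]methyl}acrylic acid
Product: 16 8α-ester of 12 with acid 15 (8α-O–CO–C(=CH2)–CH2OTBS; 6α-OH free; C1 ketone)
Conditions: DCC, DMAP (10 mol %), CH2Cl2, −20 → 0 °C
Reagents that add atoms: none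
Why: Steglich esterification at low temperature should acylate the equatorial 8-OH selectively, because the 6-OH is flanked by two ring branches and suffers a peri interaction with the C4 CH2OPMB group.

Step 11
Reactants: 16 8α-ester (6α-OH free; C1 ketone)
Product: 17 1β,6α-diol (as 16, with C1 reduced to the equatorial 1β-alcohol)
Conditions: NaBH4, CeCl3·7H2O, MeOH/THF, −40 °C
Reagents that add atoms: none
Why: Luche-type borohydride reduction should deliver hydride to C1 axially from the α face, away from the axial C10 methyl group, to give the equatorial 1β-alcohol, and the acrylate ester is not reduced at −40 °C.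

Step 12
Reactants: 17 1β,6α-diol
Product: 18 1β,6α-bis(tert-butyldimethylsilyl) ether of 17 (7β-ethynyl; 8α-acrylate ester; 4α-CH2OPMB)
Conditions: TBSOTf, 2,6-lutidine, CH2Cl2, −78 → 0 °C
Reagents that add atoms: tert-butyldimethylsilyl trifluoromethanesulfonate, CC(C)(C)[Si](C)(C)OS(=O)(=O)C(F)(F)F
Why: Silylation with the silyl triflate protects both hindered secondary alcohols, so that the 6-OH cannot lactonise onto the acylpalladium intermediate of step 13.

Step 13
Reactants: 18 1β,6α-bis(silyl ether) with 7β-ethynyl group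
Product: 19 acrylic acid (as 18, with 7β-ethynyl turned into 7β-C(=CH2)CO2H)
Conditions: Pd(OAc)2 (5 mol %), 2-(diphenylphosphino)pyridine (20 mol %), CH3SO3H (10 mol %), CO (10 bar), H2O, THF, 50 °C
Reagents that add atoms: carbon monoxide, [C-]#[O+]; water, O
Why: Palladium/2-pyridylphosphine-catalysed Markovnikov hydroxycarbonylation of the terminal alkyne should place the carboxyl group on the internal carbon and give the 2-substituted acrylic acid directly, without touching the C7 stereocentre.

Step 14
Reactants: 19 acrylic acid with 4α-CH2OPMB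
Product: 20 primary alcohol (as 19, with 4α-CH2OH)
Conditions: DDQ, CH2Cl2/pH 7 buffer, 0 °C → rt
Reagents that add atoms: none
Why: Oxidative cleavage of the PMB ether with DDQ (benzylic hydride abstraction, then hydrolysis) should free the C15 alcohol without affecting silyl ethers, acrylates or the acid.

Step 15
Reactants: 20 primary alcohol
Product: 21 aldehyde (as 20, with 4α-CHO)
Conditions: TEMPO (10 mol %), PhI(OAc)2, CH2Cl2, rt
Reagents that add atoms: none
Why: TEMPO/PhI(OAc)2 oxidation of the primary alcohol stops at the aldehyde in anhydrous CH2Cl2 and should not epimerise C4, whose formyl group is already equatorial.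

Step 16
Reactants: 21 aldehyde with three TBS ethers
Product: 22 1β,6α-dihydroxy-8α-{[2-(hydroxymethyl)acryloyl]oxy}-15-oxoeudesm-11(13)-en-12-oic acid (CNP0599450.1; 4α-CHO, 5α-H, 10β-CH3)
Conditions: HF·pyridine, pyridine, THF, 0 °C → rt; cold pH 5 buffer work-up
Reagents that add atoms: none
Why: Buffered HF·pyridine removes the three TBS ethers by fluoride-driven desilylation under mildly acidic conditions that should spare the acrylate ester and the aldehyde, and the cold buffered work-up is meant to keep the 6-hydroxy acid from lactonising.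

Compound list
1 | 3-[(4-methoxybenzyl)oxy]propanal | O=CCCOCc1ccc(OC)cc1 | starting material
2 | pent-1-en-3-one (ethyl vinyl ketone) | C=CC(=O)CC | starting material
3 | (S)-2-{[(4-methoxybenzyl)oxy]methyl}-5-oxoheptanal | O=C[C@H](COCc1ccc(OC)cc1)CCC(=O)CC | intermediate
4 | (R)-4-{[(4-methoxybenzyl)oxy]methyl}-2-methylcyclohex-2-en-1-one | CC1=C[C@H](COCc2ccc(OC)cc2)CCC1=O | intermediate
5 | trimethyl({(3S,4R)-4-{[(4-methoxybenzyl)oxy]methyl}-2-methyl-3-vinylcyclohex-1-en-1-yl}oxy)silane | C=C[C@H]1[C@H](COCc2ccc(OC)cc2)CCC(O[Si](C)(C)C)=C1C | intermediate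
6 | 3-{[(4-methoxybenzyl)oxy]methyl}-1-methyl-6-(trimethylsilyloxy)-2-vinylbicyclo[4.1.0]heptane (CH2 bridge trans to vinyl, cis to CH2OPMB) | C=C[C@H]1[C@H](COCc2ccc(OC)cc2)CC[C@]3(O[Si](C)(C)C)C[C@]13C | intermediate
7 | 3-{[(4-methoxybenzyl)oxy]methyl}-1-methyl-6-(trimethylsilyloxy)bicyclo[4.1.0]heptane-2-carbaldehyde (CHO trans to CH2 bridge and to CH2OPMB) | O=C[C@H]1[C@H](COCc2ccc(OC)cc2)CC[C@]3(O[Si](C)(C)C)C[C@]13C | intermediate
8 | 4-(trimethylsilyl)but-3-yn-1-ol | C[Si](C)(C)C#CCCO | starting material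
9 | 4-(trimethylsilyl)but-3-ynal | C[Si](C)(C)C#CCC=O | intermediate
10 | (Z)-trimethyl{[4-(trimethylsilyl)but-1-en-3-yn-1-yl]oxy}silane | C[Si](C)(C)C#C/C=C\O[Si](C)(C)C | intermediate
11 | tris-silyl decalone: C1 ketone, 4α-CH2OPMB, 6α-OSiMe3, 7β-(trimethylsilyl)ethynyl, 8α-OSiMe3, 10β-CH3, trans-fused | C[Si](C)(C)O[C@H]1C[C@]2(C)[C@@H]([C@@H](O[Si](C)(C)C)[C@@H]1C#C[Si](C)(C)C)[C@H](COCc3ccc(OC)cc3)CCC2=O | intermediate
12 | trans-decalone diol: C1 ketone, 4α-CH2OPMB, 5α-H, 6α-OH, 7β-ethynyl, 8α-OH, 10β-CH3 | O[C@H]1C[C@]2(C)[C@@H]([C@@H](O)[C@@H]1C#C)[C@H](COCc3ccc(OC)cc3)CCC2=O | intermediate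
13 | ethyl 2-(hydroxymethyl)acrylate | C=C(CO)C(=O)OCC | starting material
14 | ethyl 2-{[(tert-butyldimethylsilyl)oxy]methyl}acrylate | C=C(CO[Si](C)(C)C(C)(C)C)C(=O)OCC | intermediate
15 | 2-{[(tert-butyldimethylsilyl)oxy]methyl}acrylic acid | C=C(CO[Si](C)(C)C(C)(C)C)C(=O)O | intermediate
16 | 8α-ester of 12 with 15 (6α-OH free, C1 ketone) | C=C(CO[Si](C)(C)C(C)(C)C)C(=O)O[C@H]1C[C@]2(C)[C@@H]([C@@H](O)[C@@H]1C#C)[C@H](COCc3ccc(OC)cc3)CCC2=O | intermediate
17 | 1β,6α-diol (as 16, 1β-OH) | C=C(CO[Si](C)(C)C(C)(C)C)C(=O)O[C@H]1C[C@]2(C)[C@@H]([C@@H](O)[C@@H]1C#C)[C@H](COCc3ccc(OC)cc3)CC[C@H]2O | intermediate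
18 | 1β,6α-bis(TBS) ether of 17 | C=C(CO[Si](C)(C)C(C)(C)C)C(=O)O[C@H]1C[C@]2(C)[C@@H]([C@@H](O[Si](C)(C)C(C)(C)C)[C@@H]1C#C)[C@H](COCc3ccc(OC)cc3)CC[C@H]2O[Si](C)(C)C(C)(C)C | intermediate
19 | acrylic acid (as 18, 7β-C(=CH2)CO2H) | C=C(CO[Si](C)(C)C(C)(C)C)C(=O)O[C@H]1C[C@]2(C)[C@@H]([C@@H](O[Si](C)(C)C(C)(C)C)[C@@H]1C(=C)C(=O)O)[C@H](COCc3ccc(OC)cc3)CC[C@H]2O[Si](C)(C)C(C)(C)C | intermediate
20 | primary alcohol (as 19, 4α-CH2OH) | C=C(CO[Si](C)(C)C(C)(C)C)C(=O)O[C@H]1C[C@]2(C)[C@@H]([C@@H](O[Si](C)(C)C(C)(C)C)[C@@H]1C(=C)C(=O)O)[C@H](CO)CC[C@H]2O[Si](C)(C)C(C)(C)C | intermediate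
21 | aldehyde (as 20, 4α-CHO) | C=C(CO[Si](C)(C)C(C)(C)C)C(=O)O[C@H]1C[C@]2(C)[C@@H]([C@@H](O[Si](C)(C)C(C)(C)C)[C@@H]1C(=C)C(=O)O)[C@H](C=O)CC[C@H]2O[Si](C)(C)C(C)(C)C | intermediate
22 | 1β,6α-dihydroxy-8α-{[2-(hydroxymethyl)acryloyl]oxy}-15-oxoeudesm-11(13)-en-12-oic acid (CNP0599450.1) | C=C(CO)C(=O)O[C@H]1C[C@]2(C)[C@@H]([C@@H](O)[C@@H]1C(=C)C(=O)O)[C@H](C=O)CC[C@H]2O | target

Total step count: 16. Longest linear sequence: 12 steps (steps 1, 2, 3, 4, 7, 10, 11, 12, 13, 14, 15, 16); steps 5–6 and 8–9 are two-step side branches.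

Steps most likely to fail

Step 7 (proposed new method). The cascade may stall after the intermolecular addition if the strained σ bond is too weak a nucleophile for the silyloxocarbenium ion. The enol ether may also oligomerise, the cyclopropane may open by protonation, and simple diastereoselection at C7 may be poor. The fallback uses known reactions only and closes the ring by a radical instead of a polar path; it sets out from 7 and comes back to the route at 12. The TMSOTf-catalysed Mukaiyama aldol addition of 10 to 7 is quenched with pyridine at −78 °C and should give the β-silyloxy aldehyde F1, at which stage C7 epimers can be separated. NIS in CH2Cl2 then opens the cyclopropyl silyl ether at its CH2–C(O) bond to the β-iodo ketone F2. Et3B/O2 with (Me3Si)3SiH generates the C9 radical, which closes ring B by reversible 6-exo cyclisation onto the C8 aldehyde, so the equatorial alkoxy radical is the one trapped; this should give the silylated hydroxy ketone F3. K2CO3 in MeOH removes the remaining silyl groups and gives 12.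

Step 13. The palladium hydride may insert with the wrong orientation at the hindered, doubly flanked alkyne and give the linear acid, and the acid co-catalyst may strip the primary silyl ether. The fallback sets out from 18 and comes back at 19. Markovnikov hydrosilylation with [Cp*Ru(MeCN)3]PF6 and Et3SiH should give the 1,1-disubstituted vinylsilane F4, iododesilylation with NIS the 2-iodoalkene F5, and hydroxycarbonylation of F5 (Pd(OAc)2, PPh3, CO, H2O, Et3N, DMF) the acid 19.

Step 16. During the slow removal of the two hindered silyl ethers the freed 6-hydroxy group may lactonise onto C12 under acid catalysis, or the acyl group may migrate from O8 to O6. The fallback sets out from 19 and comes back at 22. The carboxyl group is masked with allyl bromide and KHCO3 in DMF as the allyl ester F6. DDQ gives the alcohol F7, TEMPO/PhI(OAc)2 the aldehyde F8, and HF·pyridine the desilylated allyl ester F9. The ester is then cleaved last under neutral conditions by zerovalent palladium (Pd(PPh3)4, sodium 4-toluenesulfinate, THF/MeOH, rt), and 22 is freed from its salt by cold acidification to pH 5.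

Further compounds
F1 | step 7 | β-silyloxy aldehyde: 7 extended at C6 by CH(OSiMe3)–CH(C≡C–SiMe3)–CHO, cyclopropyl silyl ether intact | O=C[C@@H](C#C[Si](C)(C)C)[C@H](O[Si](C)(C)C)[C@H]1[C@H](COCc2ccc(OC)cc2)CC[C@]3(O[Si](C)(C)C)C[C@]13C
F2 | step 7 | β-iodo ketone: 2-(iodomethyl)-2-methylcyclohexanone carrying the side chain of F1 | IC[C@]1(C)[C@@H]([C@@H](O[Si](C)(C)C)[C@H](C#C[Si](C)(C)C)C=O)[C@H](COCc2ccc(OC)cc2)CCC1=O
F3 | step 7 | silylated hydroxy ketone: as 12, with 6α-OSiMe3 and 7β-(trimethylsilyl)ethynyl | O[C@H]1C[C@]2(C)[C@@H]([C@@H](O[Si](C)(C)C)[C@@H]1C#C[Si](C)(C)C)[C@H](COCc3ccc(OC)cc3)CCC2=O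
F4 | step 13 | vinylsilane: as 18, with 7β-C(=CH2)SiEt3 | C=C(CO[Si](C)(C)C(C)(C)C)C(=O)O[C@H]1C[C@]2(C)[C@@H]([C@@H](O[Si](C)(C)C(C)(C)C)[C@@H]1C(=C)[Si](CC)(CC)CC)[C@H](COCc3ccc(OC)cc3)CC[C@H]2O[Si](C)(C)C(C)(C)C
F5 | step 13 | 2-iodoalkene: as 18, with 7β-C(=CH2)I | C=C(CO[Si](C)(C)C(C)(C)C)C(=O)O[C@H]1C[C@]2(C)[C@@H]([C@@H](O[Si](C)(C)C(C)(C)C)[C@@H]1C(=C)I)[C@H](COCc3ccc(OC)cc3)CC[C@H]2O[Si](C)(C)C(C)(C)C
F6 | step 16 | allyl ester of 19 | C=C(CO[Si](C)(C)C(C)(C)C)C(=O)O[C@H]1C[C@]2(C)[C@@H]([C@@H](O[Si](C)(C)C(C)(C)C)[C@@H]1C(=C)C(=O)OCC=C)[C@H](COCc3ccc(OC)cc3)CC[C@H]2O[Si](C)(C)C(C)(C)C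
F7 | step 16 | allyl ester alcohol (4α-CH2OH) | C=C(CO[Si](C)(C)C(C)(C)C)C(=O)O[C@H]1C[C@]2(C)[C@@H]([C@@H](O[Si](C)(C)C(C)(C)C)[C@@H]1C(=C)C(=O)OCC=C)[C@H](CO)CC[C@H]2O[Si](C)(C)C(C)(C)C
F8 | step 16 | allyl ester aldehyde (4α-CHO) | C=C(CO[Si](C)(C)C(C)(C)C)C(=O)O[C@H]1C[C@]2(C)[C@@H]([C@@H](O[Si](C)(C)C(C)(C)C)[C@@H]1C(=C)C(=O)OCC=C)[C@H](C=O)CC[C@H]2O[Si](C)(C)C(C)(C)C
F9 | step 16 | allyl ester of the target | C=C(CO)C(=O)O[C@H]1C[C@]2(C)[C@@H]([C@@H](O)[C@@H]1C(=C)C(=O)OCC=C)[C@H](C=O)CC[C@H]2O
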